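## The problem

Compound 4, (S)-13-hydroxy-1-(2,4,6-trihydroxyphenyl)hexadecan-1-one, is a phloroglucinol ring carrying one unbranched hexadecanoyl chain. The ring is an article of commerce and the chain is linear, so neither ring construction nor chain assembly is difficult in itself. The difficulty sits in one atom: C13, the only stereocentre, a secondary carbinol of S configuration eleven methylene groups from the C1 carbonyl and three carbons from the chain end C16. No second stereocentre can direct it, and its two carbon arms (the propyl group C14–C16 and the tether C2–C12) look alike to any small reagent. Substrate control and ordinary asymmetric reduction of a C13 ketone are therefore ruled out; the configuration must come from a catalyst that reads the whole chain, from a coupling that tells a heteroatom from an alkyl group, or from the chiral pool. The acylphloroglucinol head is the sensitive part: an electron-rich, oxidisable triphenol and vinylogous acid that is alkylated or acylated at oxygen and at the free ring carbons under base and can lose its acyl group under forcing acid. The secondary alcohol in turn would not survive the Lewis acids used to acylate arenes or to cleave aryl methyl ethers. The enabling feature is that C13 is the omega-minus-3 carbon of a sixteen-carbon acyl chain attached to an acidic head: C1–C16 has the length of a palmitoyl chain, and the ionisable 2,4,6-trihydroxybenzoyl unit can stand in for a carboxylate. This is the substrate pattern of the subterminal fatty-acid hydroxylases of the cytochrome P450 family, so the C13 oxygen can be introduced last, directly into the C–H bond.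

## Retrosynthesis

First disconnection: the C13–O bond of 4 is cut back to a C13–H bond, which leads to 1-(2,4,6-trihydroxyphenyl)hexadecan-1-one 3. Cutting here, and not at C12–C13 or C13–C14, avoids a chiral building block, an organometallic coupling and the phenol protection that both would entail. It removes the stereocentre and the only sp3 functional group at one stroke, so 3 is achiral and unprotected and contains only the ring, the ketone and fifteen unfunctionalised chain carbons. The price is the demand on the forward reaction: of twenty-eight methylene hydrogens, the pro-S hydrogen at C13 must be replaced by hydroxyl, with C14 and C15 left alone, the ring untouched and the oxidation stopped at the alcohol. No small-molecule oxidant can do this. An enzyme pocket that holds the head group at a fixed distance from an oxidising heme can in principle, and 3 resembles the natural substrates of such enzymes in chain length and charge.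

Second disconnection: the aryl–C1 bond of 3 is cut to give benzene-1,3,5-triol 1 and hexadecanoyl chloride 2. A cut at C2–C3 (aldol condensation, then hydrogenation of the enone) would need phenol protection and deprotection and a condensation with an enolisable aliphatic aldehyde, four steps in place of one. The aryl–C1 cut uses the innate nucleophilicity of the ring, whose three CH positions are equivalent, so no regiochemical question arises. Both 1 and 2 are bulk chemicals. The forward Friedel–Crafts acylation only has to favour C- over O-acylation and stop after one acyl group, which the deactivating, chelated ketone helps to ensure.

## Roads not taken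

Alternative 1: The cut goes through the aromatic ring. The bond between the acyl-bearing ring carbon and a hydroxylated neighbour is opened, which unfolds ring and ketone into the open-chain tetraketide methyl (S)-19-(tert-butyldimethylsilyloxy)-3,5,7-trioxodocosanoate A1. In the forward key step, base would generate the carbanion at C6 of A1, which attacks the ester carbonyl C1 in an intramolecular Claisen condensation. Loss of methoxide closes the six-membered carbocycle, and threefold enolisation gives (S)-13-(tert-butyldimethylsilyloxy)-1-(2,4,6-trihydroxyphenyl)hexadecan-1-one A2, from which desilylation would release 4.
- Merits: the stereocentre is installed early by conventional means and rides through as a remote spectator, so its configuration is never in doubt. The closure copies the way polyketide synthases of the chalcone-synthase type make this ring.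
- Weak points: the effort goes into the one part of the molecule that costs nothing, since the ring is available as 1. A1 is a poly-β-carbonyl compound that must be assembled by polyanion chemistry over many steps and tends to cyclise on its own. The cyclisation mode is hard to enforce outside an enzyme: aldol closure between C2 and C7 leads to a resorcylate, and attack through oxygen leads to pyrones. The stereocentre still has to be made separately, so the sequence would run to roughly ten steps.
- Comparison: in security of configuration this road is better than the chosen plan. The chosen plan sets against it a two-step sequence, a purchased ring and no protecting group, at the cost of resting on one untested enzymatic step.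

Alternative 2: The cut is the C12–C13 bond. Racemic 2-(1-chlorobutyl)-4,4,5,5-tetramethyl-1,3,2-dioxaborolane A3 would be coupled with {12-oxo-12-[2,4,6-tris(methoxymethoxy)phenyl]dodecyl}zinc bromide A4 under a chiral nickel–diamine catalyst. Both enantiomers of A3 pass through the same α-boryl radical and are funnelled into one secondary boronate, (S)-13-(4,4,5,5-tetramethyl-1,3,2-dioxaborolan-2-yl)-1-[2,4,6-tris(methoxymethoxy)phenyl]hexadecan-1-one A5. Its C–B bond is then oxidised with retention and the acetals are removed to give 4.
- Merits: the catalyst has to tell boron from propyl at the radical carbon, a far larger difference than propyl against undecyl. The near-symmetry of C13 is thus sidestepped by a small-molecule catalyst of an established reaction class, and the electrophile is cheap and racemic.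
- Weak points: A4 needs the phenols masked, a twelve-carbon ω-bromo ketone built on the protected ring, and zinc insertion. Oxidation and deprotection follow the coupling, about seven steps in all. The organozinc must coexist with an enolisable aryl ketone. The waxy, non-crystalline intermediates offer little chance of raising an imperfect enantiomeric excess.
- Comparison: in predictability this road is ahead of the chosen plan, because its stereocontrol does not depend on evolving a protein. The chosen plan can set against it only brevity, the absence of protecting groups and organometallic reagents, and the fact that its outcome is known after one screening campaign.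

Alternative 3: The cut is the C1–C2 bond. 2-Hydroxy-4,6-bis(methoxymethoxy)benzaldehyde A6 would add its formyl C–H bond across the terminal alkene of (S)-pentadec-14-en-4-ol A7 under a rhodium–phosphoramidite catalyst. The ortho hydroxyl chelates the acyl rhodium hydride and holds back decarbonylation, the alkene inserts in the anti-Markovnikov sense, and reductive elimination gives (S)-13-hydroxy-1-[2-hydroxy-4,6-bis(methoxymethoxy)phenyl]hexadecan-1-one A8, which acid would convert into 4.
- Merits: convergence, complete atom economy in the key step, and a stereocentre from the chiral pool (A7 would come from copper-catalysed opening of an enantiopure terminal epoxide by an alkenyl Grignard reagent). The configuration is secure and the whole sequence is about five steps.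
- Weak points: A6 is flanked by two ortho substituents and is very electron-rich, and the alkene of A7 is unactivated. Linear against branched selectivity, chain-walking of the double bond and decarbonylation all have to be suppressed by the ligand, and the phenols still need partial protection.
- Comparison: this road is better than the chosen plan in security of configuration and not much longer. The chosen plan sets against it three fewer steps and no protecting-group operations. It also keeps this chiral-pool logic in reserve: the fallback for the key step uses the same kind of epoxide-derived building block.

Key step: step 2

Assumption: the hydroxylase variant used in step 2 is taken to be obtained beforehand by directed evolution against compound 3; this enzyme development belongs to step 2 and is not counted as a synthetic step.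

## Steps

Step 1
Reactants: 1 benzene-1,3,5-triol (phloroglucinol); 2 hexadecanoyl chloride (palmitoyl chloride)
Product: 3 1-(2,4,6-trihydroxyphenyl)hexadecan-1-one
Conditions: AlCl3 (4 equiv), PhNO2, 25 to 80 °C; then ice, aq. HCl
Reagents that add atoms: none
Why: Friedel–Crafts acylation: the acylium–AlCl3 complex from 2 attacks the strongly nucleophilic ring of 1, whose three CH positions are equivalent, so no regiochemical question arises. Any aryl ester formed by O-acylation should be carried on to 3 by Fries rearrangement under the same conditions, and the aluminium-chelated ortho-hydroxy ketone is deactivated enough that one equivalent of 2 should stop at monoacylation.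

Step 2
Reactants: 3 1-(2,4,6-trihydroxyphenyl)hexadecan-1-one
Product: 4 (S)-13-hydroxy-1-(2,4,6-trihydroxyphenyl)hexadecan-1-one
Conditions: evolved CYP102A1 (P450 BM3) variant, NADP+ (cat.), D-glucose, glucose dehydrogenase, catalase, air (O2), K2HPO4/KH2PO4 buffer pH 8.0, 5% DMSO, 25 °C
Reagents that add atoms: dioxygen, O=O
Why: Proposed new method: the closest known reaction type is the subterminal (omega-minus-1 to omega-minus-3) hydroxylation of palmitic acid and of N-palmitoyl amino acids by the self-sufficient heme-thiolate monooxygenases of the CYP102 family and their evolved variants, which has not been shown for an acylphloroglucinol. In the cycle the bound substrate displaces the water ligand of the ferric (trivalent iron) heme, two electrons from NADPH arrive through the fused flavin reductase domain, O2 is bound and cleaved, and the resulting oxoiron porphyrin radical cation (formally tetravalent iron) abstracts a hydrogen atom from C13; the carbon radical recombines with the iron-bound hydroxyl faster than it can invert, so the C13–O bond forms with retention. No ring is closed, and the single new stereocentre C13 is set under catalyst control alone: the pocket has to present the pro-S hydrogen of C13 to the oxidant, and its replacement with retention gives the S alcohol (O > C12 > C14 > H). The step needs regioselectivity for C13 over C14, C15 and the eleven methylenes C2–C12, pro-S over pro-R selectivity, and chemoselectivity for the chain over the electron-rich ring and over further oxidation of 4 to the C13 ketone. The substrate contributes its shape: the chain has the sixteen carbons of a palmitoyl group, so that C13–C16 lie over the heme when the head is held at the mouth of the substrate channel, and the head is a vinylogous acid that is substantially ionised at pH 8 and can take the place of the carboxylate at the arginine and tyrosine residues there, which also keeps the ring away from the iron. The remaining discrimination has to be bred into the protein by mutagenesis of the residues lining the distal pocket (positions 82, 87, 263, 328 and 437) and the channel mouth (47, 51 and 188) and screening against 3 with chiral chromatographic analysis. Glucose dehydrogenase recycles NADPH so that O2 and glucose are the only stoichiometric reagents, and catalase destroys hydrogen peroxide from uncoupled turnover before it can attack the triphenol.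

## Compound list

1 | benzene-1,3,5-triol (phloroglucinol) | Oc1cc(O)cc(O)c1 | starting material
2 | hexadecanoyl chloride (palmitoyl chloride) | CCCCCCCCCCCCCCCC(=O)Cl | starting material
3 | 1-(2,4,6-trihydroxyphenyl)hexadecan-1-one | CCCCCCCCCCCCCCCC(=O)c1c(O)cc(O)cc1O | intermediate
4 | (S)-13-hydroxy-1-(2,4,6-trihydroxyphenyl)hexadecan-1-one | CCC[C@H](O)CCCCCCCCCCCC(=O)c1c(O)cc(O)cc1O | target

## Step count and risks

Total step count: 2. Longest linear sequence: 2 steps (1 and 2 to 3, then 3 to 4). The route has only these two steps, so both are assessed and there is no third step to list.

Step 2 (key step, proposed new method). The most likely failure is insufficient regio- and enantio-discrimination.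
- The chain can slide in a wide channel, so hydroxylation may spread over C13, C14 and C15.
- The pro-R hydrogen may be abstracted. The parent enzyme is known to favour the R-configured subterminal alcohols of palmitic acid, so the pro-S selectivity asked for here runs against its native bias.
- Weak binding of the head group, which is bulkier than a carboxylate, may uncouple the cycle, and the peroxide so formed may oxidise the ring.
- Prolonged turnover may oxidise the product further to the C13 ketone.
- Separation of positional isomers that differ only in the site of the hydroxyl will need preparative reversed-phase chromatography.

Fallback for step 2: a chiral-pool synthesis by known reactions that sets out from 1 and returns to the route at 4. Compound 1 is converted with MOMCl and NaH in DMF into 1,3,5-tris(methoxymethoxy)benzene F1. Commercial undec-10-enoyl chloride, MeNHOMe·HCl and pyridine give N-methoxy-N-methylundec-10-enamide F2. Lithiation of F1 with n-BuLi in THF at 0 °C between two of the acetal oxygens and addition of F2 should give 1-[2,4,6-tris(methoxymethoxy)phenyl]undec-10-en-1-one F3. Commercial (S)-2-propyloxirane (CCC[C@H]1CO1) is opened at its CH2 group by CH2=CHMgBr with catalytic CuI (copper monoiodide) in THF to give (S)-hept-1-en-4-ol F4; the stereocentre is taken over untouched from the epoxide. Cross-metathesis of F3 with an excess of F4 (second-generation Hoveyda–Grubbs catalyst, CH2Cl2, 40 °C) should give (S)-13-hydroxy-1-[2,4,6-tris(methoxymethoxy)phenyl]hexadec-10-en-1-one F5 as an E/Z mixture. H2 over Pd/C in EtOAc saturates the C10–C11 double bond to give (S)-13-hydroxy-1-[2,4,6-tris(methoxymethoxy)phenyl]hexadecan-1-one F6, and HCl in MeOH at 50 °C removes the three acetals to give 4. The same sequence would also supply the authentic S reference sample needed to calibrate the enzyme screen.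

Step 1. The most likely failure is loss of material to competing O-acylation, a second C-acylation and incomplete Fries rearrangement. Removal of nitrobenzene from a waxy amphiphilic product is a further source of loss.

Fallback for step 1: a Hoesch reaction that sets out from 1 and returns at 3. Commercial hexadecanenitrile, ZnCl2 and dry HCl in Et2O at 0 °C should convert 1 into 1-(2,4,6-trihydroxyphenyl)hexadecan-1-iminium chloride F7. This salt precipitates and, as a deactivated iminium salt, can be acylated neither a second time nor at oxygen. Heating F7 in water hydrolyses it to 3.

## Further compounds

F1 | step 2 | 1,3,5-tris(methoxymethoxy)benzene | COCOc1cc(OCOC)cc(OCOC)c1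
F2 | step 2 | N-methoxy-N-methylundec-10-enamide | C=CCCCCCCCCC(=O)N(C)OC
F3 | step 2 | 1-[2,4,6-tris(methoxymethoxy)phenyl]undec-10-en-1-one | C=CCCCCCCCCC(=O)c1c(OCOC)cc(OCOC)cc1OCOC
F4 | step 2 | (S)-hept-1-en-4-ol | CCC[C@H](O)CC=C
F5 | step 2 | (S)-13-hydroxy-1-[2,4,6-tris(methoxymethoxy)phenyl]hexadec-10-en-1-one (E/Z mixture) | CCC[C@H](O)CC=CCCCCCCCCC(=O)c1c(OCOC)cc(OCOC)cc1OCOC
F6 | step 2 | (S)-13-hydroxy-1-[2,4,6-tris(methoxymethoxy)phenyl]hexadecan-1-one | CCC[C@H](O)CCCCCCCCCCCC(=O)c1c(OCOC)cc(OCOC)cc1OCOC
F7 | step 1 | 1-(2,4,6-trihydroxyphenyl)hexadecan-1-iminium chloride | CCCCCCCCCCCCCCCC(=[NH2+])c1c(O)cc(O)cc1O.[Cl-]
A1 | alternative 1 | methyl (S)-19-(tert-butyldimethylsilyloxy)-3,5,7-trioxodocosanoate | CCC[C@H](O[Si](C)(C)C(C)(C)C)CCCCCCCCCCCC(=O)CC(=O)CC(=O)CC(=O)OC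
A2 | alternative 1 | (S)-13-(tert-butyldimethylsilyloxy)-1-(2,4,6-trihydroxyphenyl)hexadecan-1-one | CCC[C@H](O[Si](C)(C)C(C)(C)C)CCCCCCCCCCCC(=O)c1c(O)cc(O)cc1O
A3 | alternative 2 | racemic 2-(1-chlorobutyl)-4,4,5,5-tetramethyl-1,3,2-dioxaborolane | CCCC(Cl)B1OC(C)(C)C(C)(C)O1
A4 | alternative 2 | {12-oxo-12-[2,4,6-tris(methoxymethoxy)phenyl]dodecyl}zinc bromide | Br[Zn]CCCCCCCCCCCC(=O)c1c(OCOC)cc(OCOC)cc1OCOC
A5 | alternative 2 | (S)-13-(4,4,5,5-tetramethyl-1,3,2-dioxaborolan-2-yl)-1-[2,4,6-tris(methoxymethoxy)phenyl]hexadecan-1-one | CCC[C@H](B1OC(C)(C)C(C)(C)O1)CCCCCCCCCCCC(=O)c1c(OCOC)cc(OCOC)cc1OCOC
A6 | alternative 3 | 2-hydroxy-4,6-bis(methoxymethoxy)benzaldehyde | O=Cc1c(O)cc(OCOC)cc1OCOC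
A7 | alternative 3 | (S)-pentadec-14-en-4-ol | CCC[C@H](O)CCCCCCCCCC=C
A8 | alternative 3 | (S)-13-hydroxy-1-[2-hydroxy-4,6-bis(methoxymethoxy)phenyl]hexadecan-1-one | CCC[C@H](O)CCCCCCCCCCCC(=O)c1c(O)cc(OCOC)cc1OCOC
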